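The numbers in the tables stem from a simulated flask with constants of no real substance; scatter was added.

Per molar of charge, 1.03 M⁻¹ is what the elm run reads at 15.0 min for the split, chain material (open dimer plus open trimer) over ring material (ring plus over-reaction product), divided by the charge. This is a selectivity factor per molar.

| setting | elm | winter | dawn |
|---|---|---|---|
| starting material | 1 M | 2.0 M | 2.0 M |
| remark | run made earlier |  |  |
| time |  | 25 min | 40 min |

elm run (percent of the starting material charged)

| time / min | starting material / % | open trimer / % | ring / % | open dimer / % | over-reaction product / % |
|---|---|---|---|---|---|
| 1.33 | 63.2 | 1.8 | 12.2 | 20.7 | 0.5 |
| 2.50 | 45.8 | 4.4 | 19.3 | 27.8 | 1.3 |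
| 4.00 | 31.7 | 7.4 | 24.1 | 32.1 | 3.4 |
| 8.00 | 15.1 | 11.8 | 28.7 | 34.6 | 10.1 |
| 15.0 | 3.9 | 15.1 | 24.7 | 34.0 | 23.0 |

(scatter of a reading: 0.5 percentage points)

- in percentages every species weighs as the starting material in it: one open dimer counts as two
- in percentages every species weighs as the starting material in it: one open trimer counts as three
- on the list of suspects stand: 2 starting material -> open dimer; starting material + open dimer -> open trimer; starting material -> ring; ring -> over-reaction product

* which of these there is most of at the end, counted by the starting material in it, winter (ring / open trimer / over-reaction product / open dimer)
* which of these there is most of at the end, counted by the starting material in it, dawn (ring / open trimer / over-reaction product / open dimer)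
* how much there is at the end of the one of these that leads, in percent of the starting material charged: winter
* how much there is at the end of the one of these that leads, in percent of the starting material charged: dawn

You asked for a quick number, with the hunch that over-reaction product has taken the lead in dawn by 40 min. We reckon otherwise, and c(starting material) is the concentration to watch. Taken as written, the chain steps on the list of suspects are second order and ring closure is first order, so at equal percentages of the charge the ratio of their rates goes with the charge. As an estimate, then, a charge twice that of elm should give twice elm's ratio of chain material to ring material:

chain material / ring material = 1.03 M⁻¹ × 2.0 M = 2.06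

ring material, as share of chain and ring material together = 32.7%

We expect over-reaction product to stay within that share in both flasks. Chain material gets 67.3%, and in elm open dimer reads higher than open trimer, so open dimer is our choice for both. The split gives no figure for open dimer itself.

The forecast has open dimer in winter at 37% (34.5% to 39.5%) and open dimer in dawn at 37% (34.5% to 39.5%): “Dimer stays frozen once starting material is gone, so it leads at both times.”

The flask gives open dimer at 38.5% in winter and open dimer at 38.3% in dawn.

    2 starting material → open dimer (k = 0.00220 M⁻¹ s⁻¹)
    starting material + open dimer → open trimer (k = 0.00170 M⁻¹ s⁻¹)
    starting material → ring (k = 0.00210 s⁻¹)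
    ring → over-reaction product (k = 0.00100 s⁻¹)

Winter's ring material is 34.3% of chain and ring material together against our 32.7%, a split of 0.956 M⁻¹. In winter open dimer is made 2.27 times as fast as it is used up at 2.35 min, and with starting material down to 0.382% at 25.0 min it still reads 38.3% at 250 min.

In a flask like winter with 0.80 M, the split gives 0.823, so ring material should be 54.8% of chain and ring material together. Computed, it is 55.3%, and over-reaction product leads there at 37.1%, with open dimer at 31.4%.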